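## Retrosynthetic overview

- Kanzonol I (23) ⇐ (3R)‑3‑hydroxymethyl isoflavan 20 by desilylation, Rh decarbonylation and oxidation. The strategy rests on C3 of the pyran ring C carrying two methylene arms, C2 (to O1) and C4 (to C4a of ring A); a CH2OH in place of H‑3 makes C3 the centre of a prochiral 2‑aryl‑2‑benzylpropane‑1,3‑diol.
- 20 ⇐ diol 19 by disconnection of C8a–O1: Pd‑catalysed enantioselective O‑arylation of the ring‑A bromide by one of the two enantiotopic CH2OH groups closes ring C and fixes C3.
- 19 ⇐ malonate 18 ⇐ arylmalonate 16 + benzyl bromide 8 (C3–C4 bond by enolate alkylation), then hydride reduction.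
- 16 ⇐ chromenyl bromide 14 + diethyl malonate; 14 ⇐ 4‑bromoresorcinol by propargyl ether Claisen cyclisation. 8 ⇐ 4‑bromo‑2,6‑dimethoxybenzaldehyde (CHO → prenyl, then formylation beside Br).
- Ring order: rings A and B come from the starting arenes, the dimethylpyran ring on ring B is formed in step 9, the chroman pyran ring C last in step 13.

Key step: step 13

Assumption: the sense of induction of the chiral ligand on this substrate cannot be read from the structure; both ligand antipodes are available, and the one that closes the pro‑R hydroxymethyl arm (giving (R)‑20) is used.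
Numbering in the text is isoflavan numbering (O1, C2, C3, C4, C4a, C5–C8, C8a; primes for ring B).

## Route

Step 1
Reactants: 1 4-bromo-2,6-dimethoxybenzaldehyde
Product: 2 (4-bromo-2,6-dimethoxyphenyl)methanol
Conditions: NaBH4, MeOH/THF, 0 °C
Reagents that add atoms: none
Why: Borohydride reduction of the aryl aldehyde should be clean because the aryl bromide and the ethers are inert to NaBH4.

Step 2
Reactants: 2 (4-bromo-2,6-dimethoxyphenyl)methanol
Product: 3 5-bromo-2-(bromomethyl)-1,3-dimethoxybenzene
Conditions: PBr3, CH2Cl2, 0 °C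
Reagents that add atoms: phosphorus tribromide BrP(Br)Br
Why: The electron-rich benzylic alcohol should be displaced readily through its phosphite ester, and no acid-sensitive group is present yet.

Step 3
Reactants: 3 5-bromo-2-(bromomethyl)-1,3-dimethoxybenzene
Product: 4 5-bromo-1,3-dimethoxy-2-(3-methylbut-2-en-1-yl)benzene
Conditions: (2-methylprop-1-en-1-yl)MgBr, CuI (10 mol %), THF, −30 → 0 °C
Reagents that add atoms: (2-methylprop-1-en-1-yl)magnesium bromide CC(C)=C[Mg]Br
Why: Copper-catalysed sp3–sp2 cross-coupling of a benzylic bromide with an alkenyl Grignard reagent should build the prenyl chain with the alkene position fixed by the reagent, while the aryl bromide is left untouched by the organocopper species at low temperature.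

Step 4
Reactants: 4 5-bromo-1,3-dimethoxy-2-(3-methylbut-2-en-1-yl)benzene
Product: 6 6-bromo-2,4-dimethoxy-3-(3-methylbut-2-en-1-yl)benzaldehyde, via aryllithium 5 (not isolated)
Conditions: LDA, THF, −78 °C; DMF, −78 → 0 °C; aq NH4Cl
Reagents that add atoms: N,N-dimethylformamide CN(C)C=O
Why: Directed ortho-metalation should occur at one of the two symmetry-equivalent ring C–H bonds, each flanked by OMe and Br and so the most acidic site for a lithium amide, and the aryllithium, which holds its bromide at −78 °C, is formylated by DMF.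

Step 5
Reactants: 6 6-bromo-2,4-dimethoxy-3-(3-methylbut-2-en-1-yl)benzaldehyde
Product: 7 [6-bromo-2,4-dimethoxy-3-(3-methylbut-2-en-1-yl)phenyl]methanol
Conditions: NaBH4, MeOH, 0 °C
Reagents that add atoms: none
Why: Borohydride reduction of the hindered aldehyde should proceed without touching the aryl bromide or the prenyl alkene.

Step 6
Reactants: 7 [6-bromo-2,4-dimethoxy-3-(3-methylbut-2-en-1-yl)phenyl]methanol
Product: 8 1-bromo-2-(bromomethyl)-3,5-dimethoxy-4-(3-methylbut-2-en-1-yl)benzene
Conditions: CBr4, PPh3, CH2Cl2, 0 °C; used promptly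
Reagents that add atoms: carbon tetrabromide BrC(Br)(Br)Br
Why: The Appel reaction should convert the benzylic alcohol to the bromide under neutral conditions, so that no HBr is present to add across the prenyl alkene.

Step 7
Reactants: 9 4-bromoresorcinol
Product: 10 2-bromo-5-[(triisopropylsilyl)oxy]phenol
Conditions: TIPSCl (1.0 equiv), imidazole, CH2Cl2, 0 °C
Reagents that add atoms: chlorotriisopropylsilane CC(C)[Si](Cl)(C(C)C)C(C)C
Why: Silylation with the bulky chlorosilane should be sterically governed and take the hydroxyl para to bromine, flanked only by hydrogens, in preference to the hydroxyl shielded by the ortho bromine.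

Step 8
Reactants: 10 2-bromo-5-[(triisopropylsilyl)oxy]phenol; 11 3-chloro-3-methylbut-1-yne
Product: 12 {4-bromo-3-[(2-methylbut-3-yn-2-yl)oxy]phenoxy}triisopropylsilane
Conditions: DBU, CuCl2·2H2O (cat.), MeCN, 0 °C
Reagents that add atoms: none
Why: Copper-catalysed O-propargylation of a phenol with a tertiary propargylic chloride (through a copper acetylide/allenylidene species) should give the hindered aryl 1,1-dimethylpropargyl ether under mildly basic conditions that the aryl silyl ether tolerates.

Step 9
Reactants: 12 {4-bromo-3-[(2-methylbut-3-yn-2-yl)oxy]phenoxy}triisopropylsilane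
Product: 14 [(8-bromo-2,2-dimethyl-2H-chromen-5-yl)oxy]triisopropylsilane, via allenylphenol 13 (not isolated)
Conditions: o-xylene, reflux (ca. 145 °C)
Reagents that add atoms: none
Why: Aromatic propargyl Claisen rearrangement, 1,5-hydrogen shift and oxa-6π electrocyclisation should give a single 2H-chromene, because the only free ortho carbon is the one between the two oxygens (the other is blocked by bromine).

Step 10
Reactants: 14 [(8-bromo-2,2-dimethyl-2H-chromen-5-yl)oxy]triisopropylsilane; 15 diethyl malonate
Product: 16 diethyl 2-{2,2-dimethyl-5-[(triisopropylsilyl)oxy]-2H-chromen-8-yl}malonate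
Conditions: Pd(dba)2 (3 mol %), P(t-Bu)3·HBF4 (6 mol %), K3PO4, toluene, 80 °C
Reagents that add atoms: none
Why: Palladium-catalysed α-arylation of a malonate enolate with a bulky electron-rich trialkylphosphine should couple the electron-rich ortho-oxygenated aryl bromide, and it stops at mono-arylation because the product enolate is hindered and poorly nucleophilic.

Step 11
Reactants: 16 diethyl 2-{2,2-dimethyl-5-[(triisopropylsilyl)oxy]-2H-chromen-8-yl}malonate; 8 1-bromo-2-(bromomethyl)-3,5-dimethoxy-4-(3-methylbut-2-en-1-yl)benzene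
Product: 18 diethyl 2-[6-bromo-2,4-dimethoxy-3-(3-methylbut-2-en-1-yl)benzyl]-2-{2,2-dimethyl-5-[(triisopropylsilyl)oxy]-2H-chromen-8-yl}malonate, via sodium enolate 17 (not isolated)
Conditions: NaH, DMF, 0 °C; then 8, 0 °C → rt
Reagents that add atoms: none
Why: SN2 C-alkylation of the stabilised malonate enolate by the activated benzylic bromide, which has no β-hydrogen and so cannot eliminate, should create the fully substituted prochiral carbon (the future C3) and the C3–C4 bond.

Step 12
Reactants: 18 diethyl 2-[6-bromo-2,4-dimethoxy-3-(3-methylbut-2-en-1-yl)benzyl]-2-{2,2-dimethyl-5-[(triisopropylsilyl)oxy]-2H-chromen-8-yl}malonate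
Product: 19 2-[6-bromo-2,4-dimethoxy-3-(3-methylbut-2-en-1-yl)benzyl]-2-{2,2-dimethyl-5-[(triisopropylsilyl)oxy]-2H-chromen-8-yl}propane-1,3-diol
Conditions: LiAlH4, THF, 0 °C → rt; Rochelle salt work-up
Reagents that add atoms: none
Why: Hydride reduction of both esters of a non-enolisable disubstituted malonate should give the prochiral 1,3-diol, with the aryl bromide and the aryl silyl ether surviving at or below room temperature.

Step 13
Reactants: 19 2-[6-bromo-2,4-dimethoxy-3-(3-methylbut-2-en-1-yl)benzyl]-2-{2,2-dimethyl-5-[(triisopropylsilyl)oxy]-2H-chromen-8-yl}propane-1,3-diol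
Product: 20 [(3R)-3-{2,2-dimethyl-5-[(triisopropylsilyl)oxy]-2H-chromen-8-yl}-5,7-dimethoxy-6-(3-methylbut-2-en-1-yl)chroman-3-yl]methanol
Conditions: Pd(OAc)2 (5 mol %), chiral spirobiindane diphosphine monoxide SDP(O) (single enantiomer, 8 mol %), Cs2CO3, toluene, 70 °C
Reagents that add atoms: none
Why: Oxidative addition of Pd(0) into the C8a–Br bond, exchange of bromide for the caesium alkoxide of one CH2OH arm and C–O reductive elimination should give the chroman; the closest known reaction type is the Pd-catalysed enantioselective desymmetrising intramolecular O-arylation of 2-(2-bromobenzyl)propane-1,3-diols to 3-hydroxymethylchromans with a chiral spiro phosphine/phosphine-oxide ligand. Ring C closes in a 6-exo sense (oxygen attacks the aryl carbon from which bromide departs) through a seven-membered aryl–Pd–alkoxide chelate, helped by the Thorpe–Ingold effect of the fully substituted C3. The new stereocentre C3 is controlled by the ligand alone: the two arms are enantiotopic, the chiral pocket decides which alkoxide is bound and eliminated, closure of the pro-R arm gives (R)-20, and the quaternary centre cannot epimerise afterwards. The step needs enantiotopic-group selection and C–O coupling in preference to β-hydride elimination of the Pd alkoxide; the size difference between the chromenyl group and the spare CH2OH at the prochiral carbon gives the ligand its handle, the bromide has only one ortho substituent and is not deactivated by resonance (both OMe groups are meta to it), and neither alkene can reach the aryl–Pd centre for a Heck reaction.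

Step 14
Reactants: 20 [(3R)-3-{2,2-dimethyl-5-[(triisopropylsilyl)oxy]-2H-chromen-8-yl}-5,7-dimethoxy-6-(3-methylbut-2-en-1-yl)chroman-3-yl]methanol
Product: 21 (3S)-3-{2,2-dimethyl-5-[(triisopropylsilyl)oxy]-2H-chromen-8-yl}-5,7-dimethoxy-6-(3-methylbut-2-en-1-yl)chroman-3-carbaldehyde
Conditions: Dess–Martin periodinane, CH2Cl2, 0 °C → rt
Reagents that add atoms: none
Why: Dess–Martin oxidation of the neopentyl-type primary alcohol should give the aldehyde without touching the alkenes, and the α-carbon has no hydrogen, so its configuration is untouched (the descriptor changes to S only through the CIP priorities).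

Step 15
Reactants: 21 (3S)-3-{2,2-dimethyl-5-[(triisopropylsilyl)oxy]-2H-chromen-8-yl}-5,7-dimethoxy-6-(3-methylbut-2-en-1-yl)chroman-3-carbaldehyde
Product: 22 {[8-((3R)-5,7-dimethoxy-6-(3-methylbut-2-en-1-yl)chroman-3-yl)-2,2-dimethyl-2H-chromen-5-yl]oxy}triisopropylsilane
Conditions: RhCl(PPh3)3 (1.1 equiv), degassed toluene, 110 °C
Reagents that add atoms: none
Why: Tsuji–Wilkinson decarbonylation (formyl C–H oxidative addition, alkyl migration from CO to rhodium and C–H reductive elimination, each with retention) should replace the formyl group by hydrogen on the same face, so the C3 configuration set in step 13 becomes the (3R) tertiary centre.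

Step 16
Reactants: 22 {[8-((3R)-5,7-dimethoxy-6-(3-methylbut-2-en-1-yl)chroman-3-yl)-2,2-dimethyl-2H-chromen-5-yl]oxy}triisopropylsilane
Product: 23 kanzonol I
Conditions: TBAF, THF, 0 °C; aq NH4Cl
Reagents that add atoms: none
Why: Fluoride cleavage of the aryl silyl ether, driven by the Si–F bond, should free the 4'-phenol without affecting the methyl ethers, the alkenes or the C3–H centre.

## Compound list

1 | 4-bromo-2,6-dimethoxybenzaldehyde | COc1cc(Br)cc(OC)c1C=O | starting material
2 | (4-bromo-2,6-dimethoxyphenyl)methanol | COc1cc(Br)cc(OC)c1CO | intermediate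
3 | 5-bromo-2-(bromomethyl)-1,3-dimethoxybenzene | COc1cc(Br)cc(OC)c1CBr | intermediate
4 | 5-bromo-1,3-dimethoxy-2-(3-methylbut-2-en-1-yl)benzene | COc1cc(Br)cc(OC)c1CC=C(C)C | intermediate
5 | [6-bromo-2,4-dimethoxy-3-(3-methylbut-2-en-1-yl)phenyl]lithium (not isolated) | [Li]c1c(Br)cc(OC)c(CC=C(C)C)c1OC | intermediate
6 | 6-bromo-2,4-dimethoxy-3-(3-methylbut-2-en-1-yl)benzaldehyde | COc1cc(Br)c(C=O)c(OC)c1CC=C(C)C | intermediate
7 | [6-bromo-2,4-dimethoxy-3-(3-methylbut-2-en-1-yl)phenyl]methanol | COc1cc(Br)c(CO)c(OC)c1CC=C(C)C | intermediate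
8 | 1-bromo-2-(bromomethyl)-3,5-dimethoxy-4-(3-methylbut-2-en-1-yl)benzene | COc1cc(Br)c(CBr)c(OC)c1CC=C(C)C | intermediate
9 | 4-bromoresorcinol | Oc1ccc(Br)c(O)c1 | starting material
10 | 2-bromo-5-[(triisopropylsilyl)oxy]phenol | Oc1cc(O[Si](C(C)C)(C(C)C)C(C)C)ccc1Br | intermediate
11 | 3-chloro-3-methylbut-1-yne | CC(C)(Cl)C#C | starting material
12 | {4-bromo-3-[(2-methylbut-3-yn-2-yl)oxy]phenoxy}triisopropylsilane | C#CC(C)(C)Oc1cc(O[Si](C(C)C)(C(C)C)C(C)C)ccc1Br | intermediate
13 | 6-bromo-2-(3-methylbuta-1,2-dien-1-yl)-3-[(triisopropylsilyl)oxy]phenol (not isolated) | Oc1c(Br)ccc(O[Si](C(C)C)(C(C)C)C(C)C)c1C=C=C(C)C | intermediate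
14 | [(8-bromo-2,2-dimethyl-2H-chromen-5-yl)oxy]triisopropylsilane | Brc1ccc(O[Si](C(C)C)(C(C)C)C(C)C)c2c1OC(C)(C)C=C2 | intermediate
15 | diethyl malonate | CCOC(=O)CC(=O)OCC | starting material
16 | diethyl 2-{2,2-dimethyl-5-[(triisopropylsilyl)oxy]-2H-chromen-8-yl}malonate | CCOC(=O)C(C(=O)OCC)c1ccc(O[Si](C(C)C)(C(C)C)C(C)C)c2c1OC(C)(C)C=C2 | intermediate
17 | sodium enolate of 16 (not isolated) | [Na+].CCOC([O-])=C(C(=O)OCC)c1ccc(O[Si](C(C)C)(C(C)C)C(C)C)c2c1OC(C)(C)C=C2 | intermediate
18 | diethyl 2-[6-bromo-2,4-dimethoxy-3-(3-methylbut-2-en-1-yl)benzyl]-2-{2,2-dimethyl-5-[(triisopropylsilyl)oxy]-2H-chromen-8-yl}malonate | CCOC(=O)C(Cc1c(Br)cc(OC)c(CC=C(C)C)c1OC)(C(=O)OCC)c1ccc(O[Si](C(C)C)(C(C)C)C(C)C)c2c1OC(C)(C)C=C2 | intermediate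
19 | 2-[6-bromo-2,4-dimethoxy-3-(3-methylbut-2-en-1-yl)benzyl]-2-{2,2-dimethyl-5-[(triisopropylsilyl)oxy]-2H-chromen-8-yl}propane-1,3-diol (prochiral) | COc1cc(Br)c(CC(CO)(CO)c2ccc(O[Si](C(C)C)(C(C)C)C(C)C)c3c2OC(C)(C)C=C3)c(OC)c1CC=C(C)C | intermediate
20 | [(3R)-3-{2,2-dimethyl-5-[(triisopropylsilyl)oxy]-2H-chromen-8-yl}-5,7-dimethoxy-6-(3-methylbut-2-en-1-yl)chroman-3-yl]methanol | COc1cc2c(c(OC)c1CC=C(C)C)C[C@](CO)(c1ccc(O[Si](C(C)C)(C(C)C)C(C)C)c3c1OC(C)(C)C=C3)CO2 | intermediate
21 | (3S)-3-{2,2-dimethyl-5-[(triisopropylsilyl)oxy]-2H-chromen-8-yl}-5,7-dimethoxy-6-(3-methylbut-2-en-1-yl)chroman-3-carbaldehyde | COc1cc2c(c(OC)c1CC=C(C)C)C[C@](C=O)(c1ccc(O[Si](C(C)C)(C(C)C)C(C)C)c3c1OC(C)(C)C=C3)CO2 | intermediate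
22 | 4'-O-triisopropylsilyl kanzonol I, (3R) | COc1cc2c(c(OC)c1CC=C(C)C)C[C@H](c1ccc(O[Si](C(C)C)(C(C)C)C(C)C)c3c1OC(C)(C)C=C3)CO2 | intermediate
23 | kanzonol I, (3R)-3-(5-hydroxy-2,2-dimethyl-2H-chromen-8-yl)-5,7-dimethoxy-6-(3-methylbut-2-en-1-yl)chroman | COc1cc2c(c(OC)c1CC=C(C)C)C[C@H](c1ccc(O)c3c1OC(C)(C)C=C3)CO2 | target

## Step count and risks

Total step count: 16. Longest linear sequence: 12 steps (steps 1–6 and 11–16); the ring-B branch (steps 7–10) joins at step 11.

Steps most likely to fail:

**1. Step 13 (desymmetrising O-arylation).** The ligand may discriminate poorly between the two enantiotopic hydroxymethyl arms on this bulky substrate, and slow C–O reductive elimination may let β-hydride elimination of the Pd alkoxide (with hydrodebromination) take over. The fallback moves the group selection to an enzyme and makes the ring closure achiral. It sets out from 19 and comes back at 20.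
- Lipase-catalysed mono-acetylation of 19 (vinyl acetate, MTBE, rt; lipase selected by screening, for example Burkholderia cepacia lipase or Candida antarctica lipase B, for acetylation of the pro-R arm) should give monoacetate F1.
- The free hydroxyl is capped with dihydropyran/PPTS (CH2Cl2) to give acetate THP ether F2. An acetal is chosen because it cannot migrate between the two arms under base, unlike an acyl or silyl group.
- DIBAL-H (CH2Cl2, −78 °C) removes the acetate to give mono-THP diol F3, with the pro-R hydroxymethyl now free.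
- Achiral intramolecular Pd-catalysed etherification (Pd(OAc)2, 2-(di-tert-butylphosphino)-1,1'-binaphthyl, Cs2CO3, toluene, 70 °C) closes ring C to THP-protected chroman F4.
- PPTS in MeOH (40 °C) releases 20.

**2. Step 15 (decarbonylation).** Oxidative addition to the hindered neopentyl-type formyl group may be slow, the tertiary benzylic alkylrhodium may undergo β-hydride elimination to isoflavenes, and homolysis of the benzylic C–Rh bond would erode the configuration. The fallback gives up the spare carbon and sets the C3–H centre directly by auxiliary-controlled alkylation, replacing steps 11–15. It sets out from 16 and 8 and comes back at 22.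
- Ester cleavage of 16 with Me3SnOH (1,2-dichloroethane, 80 °C), which spares the aryl silyl ether, with loss of CO2 from the malonic acid on heating, should give arylacetic acid F5.
- Activation as the mixed pivalic anhydride (PivCl, Et3N, THF, −20 °C) and acylation of lithiated (R)-4-benzyloxazolidin-2-one gives imide F6.
- Evans alkylation (NaHMDS, THF, −78 °C; then 8) should place the benzyl group anti to the auxiliary substituent on the Z-enolate and give the (2R)-alkylated imide F7.
- LiBH4 (Et2O, 1 equiv H2O, 0 °C) cleaves the auxiliary to the (2R)-primary alcohol F8.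
- Achiral intramolecular Pd-catalysed etherification (Pd(OAc)2, 2-(di-tert-butylphosphino)-1,1'-binaphthyl, Cs2CO3, toluene, 60 °C) closes ring C and gives 22.

**3. Step 4 (formylation beside bromine).** The ortho-bromo aryllithium may lose LiBr (aryne formation) before it is trapped, and the base may instead remove a proton from the doubly activated ArCH2–CH= position of the prenyl chain. The fallback replaces deprotonation by electrophilic aromatic substitution. It sets out from 4 and comes back at 6.
- Vilsmeier–Haack formylation (POCl3, DMF, 0 → 70 °C) should attack the same position, which is para to one methoxy group and ortho to the other, to give iminium salt F9.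
- Hydrolysis with aqueous NaOAc gives 6.

Further compounds
F1 | step 13 | (2R)-2-[6-bromo-2,4-dimethoxy-3-(3-methylbut-2-en-1-yl)benzyl]-2-{2,2-dimethyl-5-[(triisopropylsilyl)oxy]-2H-chromen-8-yl}-3-hydroxypropyl acetate (monoacetate of 19, pro-R arm acetylated) | COc1cc(Br)c(C[C@](CO)(c2ccc(O[Si](C(C)C)(C(C)C)C(C)C)c3c2OC(C)(C)C=C3)COC(C)=O)c(OC)c1CC=C(C)C
F2 | step 13 | tetrahydropyran-2-yl ether of F1 (mixture of epimers at the acetal carbon) | COc1cc(Br)c(C[C@](COC2CCCCO2)(c2ccc(O[Si](C(C)C)(C(C)C)C(C)C)c3c2OC(C)(C)C=C3)COC(C)=O)c(OC)c1CC=C(C)C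
F3 | step 13 | mono-tetrahydropyran-2-yl ether of 19 with the pro-R hydroxymethyl group free (mixture of epimers at the acetal carbon) | COc1cc(Br)c(C[C@](COC2CCCCO2)(c2ccc(O[Si](C(C)C)(C(C)C)C(C)C)c3c2OC(C)(C)C=C3)CO)c(OC)c1CC=C(C)C
F4 | step 13 | tetrahydropyran-2-yl ether of 20 (mixture of epimers at the acetal carbon) | COc1cc2c(c(OC)c1CC=C(C)C)C[C@](COC1CCCCO1)(c1ccc(O[Si](C(C)C)(C(C)C)C(C)C)c3c1OC(C)(C)C=C3)CO2
F5 | step 15 | {2,2-dimethyl-5-[(triisopropylsilyl)oxy]-2H-chromen-8-yl}acetic acid | OC(=O)Cc1ccc(O[Si](C(C)C)(C(C)C)C(C)C)c2c1OC(C)(C)C=C2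
F6 | step 15 | (4R)-4-benzyl-3-({2,2-dimethyl-5-[(triisopropylsilyl)oxy]-2H-chromen-8-yl}acetyl)oxazolidin-2-one | O=C1OC[C@@H](Cc2ccccc2)N1C(=O)Cc1ccc(O[Si](C(C)C)(C(C)C)C(C)C)c2c1OC(C)(C)C=C2
F7 | step 15 | (4R)-4-benzyl-3-[(2R)-3-[6-bromo-2,4-dimethoxy-3-(3-methylbut-2-en-1-yl)phenyl]-2-{2,2-dimethyl-5-[(triisopropylsilyl)oxy]-2H-chromen-8-yl}propanoyl]oxazolidin-2-one | O=C1OC[C@@H](Cc2ccccc2)N1C(=O)[C@H](Cc1c(Br)cc(OC)c(CC=C(C)C)c1OC)c1ccc(O[Si](C(C)C)(C(C)C)C(C)C)c2c1OC(C)(C)C=C2
F8 | step 15 | (2R)-3-[6-bromo-2,4-dimethoxy-3-(3-methylbut-2-en-1-yl)phenyl]-2-{2,2-dimethyl-5-[(triisopropylsilyl)oxy]-2H-chromen-8-yl}propan-1-ol | OC[C@H](Cc1c(Br)cc(OC)c(CC=C(C)C)c1OC)c1ccc(O[Si](C(C)C)(C(C)C)C(C)C)c2c1OC(C)(C)C=C2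
F9 | step 4 | N-[6-bromo-2,4-dimethoxy-3-(3-methylbut-2-en-1-yl)benzylidene]-N-methylmethanaminium chloride | [Cl-].C[N+](C)=Cc1c(Br)cc(OC)c(CC=C(C)C)c1OC
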